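Rings are lettered A to D along the chain: A is the terminal 3,5-dihydroxyphenoxy ring; B carries O–A at C1, hydroxyls at C2 and C4 and O–C at C6; C carries O–B at C1 and ring D at C5; D is the 2,4,6-trihydroxyphenyl ring, with D1 bonded to ring C.
Retrosynthesis: first the eight O-alkyl bonds, then ring D itself (bonds D1–D2, D5–D6 and D2–D3) back to a silyl ynol ether on ring C C5 and 3-ethoxycyclobutenone, then the alkyne back to an aldehyde, then the B–O–C ether and last the A–O–B ether.
Enabling feature: D1 sits between two oxygen-bearing carbons (D2, D6) with a third oxygen para at D4, the pattern a 3-alkoxyvinylketene and an aryl ynol ether deliver, so the tetra-ortho-substituted C5–D1 axis can begin as an unhindered aryl–alkyne bond.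
Forward: ring B (from 5-iodovanillin) receives ring A by Chan–Lam coupling and is trimmed to the AB iodide; ring C (formylated 2,4,6-trimethoxyphenol) is attached by Ullmann coupling; the aldehyde becomes the alkyne and then the ynol ether; ring D is grown last by benzannulation; BBr3 unmasks all phenols.
Stereochemistry: the target has no stereocentre and, ring D being symmetric, no stereogenic axis, so nothing has to be set or protected.

Key step: step 9

Assumption: 2,4,6-trimethoxyphenol is treated as a purchasable compound; it is otherwise the Dakin oxidation product of the common 2,4,6-trimethoxybenzaldehyde.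

In the names below, Ar = 3-[2-(3,5-dimethoxyphenoxy)-3,5-dimethoxyphenoxy]-2,4,6-trimethoxyphenyl.

Step 1
Reactants: 1 5-iodovanillin (4-hydroxy-3-iodo-5-methoxybenzaldehyde); 2 3,5-dimethoxyphenylboronic acid
Product: 3 4-(3,5-dimethoxyphenoxy)-3-iodo-5-methoxybenzaldehyde
Conditions: Cu(OAc)2 (20 mol %), pyridine, 4 Å MS, CH2Cl2, O2 (1 atm), rt
Reagents that add atoms: none
Why: Chan–Lam oxidative C–O coupling, in which the copper phenoxide transmetallates with the arylboronic acid and eliminates the diaryl ether at room temperature, conditions under which di-ortho-substituted phenols are competent and the aryl iodide and aldehyde are spectators.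

Step 2
Reactants: 3 4-(3,5-dimethoxyphenoxy)-3-iodo-5-methoxybenzaldehyde
Product: 5 4-(3,5-dimethoxyphenoxy)-3-iodo-5-methoxyphenol, via aryl formate 4 (not isolated)
Conditions: mCPBA, CH2Cl2, 0 °C → rt; aq. NaHCO3 wash; then K2CO3 (cat.), MeOH, rt
Reagents that add atoms: 3-chloroperoxybenzoic acid (mCPBA), O=C(OO)c1cccc(Cl)c1
Why: Baeyer–Villiger oxidation in its Dakin-type use, where the ring carbon para to the aryloxy donor migrates to oxygen in preference to hydride and mild methanolysis of formate 4 should release the phenol without disturbing the iodide or the diaryl ether.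

Step 3
Reactants: 5 4-(3,5-dimethoxyphenoxy)-3-iodo-5-methoxyphenol
Product: 6 2-(3,5-dimethoxyphenoxy)-1-iodo-3,5-dimethoxybenzene (AB iodide)
Conditions: MeI, K2CO3, acetone, reflux
Reagents that add atoms: iodomethane, CI
Why: Williamson methylation of an unhindered phenoxide caps the oxygen that becomes the ring B C4 hydroxyl as the same methyl ether used on the other rings.

Step 4
Reactants: 7 2,4,6-trimethoxyphenol
Product: 9 3-hydroxy-2,4,6-trimethoxybenzaldehyde, via iminium salt 8 (not isolated)
Conditions: POCl3, DMF, 0 → 50 °C; then H2O, 50 °C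
Reagents that add atoms: N,N-dimethylformamide, CN(C)C=O; water, O
Why: Vilsmeier–Haack formylation, in which the two free ring positions are equivalent and each lies ortho or para to three methoxy groups, so only one aldehyde can form, the formyl group deactivates the ring against a second attack and the aqueous hydrolysis also removes any O-formyl group.

Step 5
Reactants: 6 2-(3,5-dimethoxyphenoxy)-1-iodo-3,5-dimethoxybenzene; 9 3-hydroxy-2,4,6-trimethoxybenzaldehyde
Product: 10 3-[2-(3,5-dimethoxyphenoxy)-3,5-dimethoxyphenoxy]-2,4,6-trimethoxybenzaldehyde (ABC aldehyde, ArCHO)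
Conditions: CuI (10 mol %), picolinic acid (20 mol %), K3PO4, DMSO, 90 °C
Reagents that add atoms: none
Why: Ullmann-type copper-catalysed diaryl ether synthesis with a picolinate ligand, a system that tolerates ortho substituents on both partners; here the doubly flanked centre is the nucleophilic phenoxide, the iodide has only one ortho substituent, and the non-enolisable aldehyde is inert to K3PO4.

Step 6
Reactants: 10 3-[2-(3,5-dimethoxyphenoxy)-3,5-dimethoxyphenoxy]-2,4,6-trimethoxybenzaldehyde
Product: 11 1-[2-(3,5-dimethoxyphenoxy)-3,5-dimethoxyphenoxy]-3-ethynyl-2,4,6-trimethoxybenzene (ArC≡CH)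
Conditions: dimethyl (1-diazo-2-oxopropyl)phosphonate, K2CO3, MeOH/THF, 0 °C → rt
Reagents that add atoms: dimethyl (1-diazo-2-oxopropyl)phosphonate, CC(=O)C(=[N+]=[N-])P(=O)(OC)OC
Why: Ohira–Bestmann variant of the Seyferth–Gilbert homologation, in which the diazomethylphosphonate anion released by methanolysis adds to the aldehyde, eliminates dimethyl phosphate and loses N2 with 1,2-hydride shift to the terminal alkyne under mild base that the aryl ethers ignore.

Step 7
Reactants: 11 1-[2-(3,5-dimethoxyphenoxy)-3,5-dimethoxyphenoxy]-3-ethynyl-2,4,6-trimethoxybenzene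
Product: 14 (Ar-ethynyloxy)tri(propan-2-yl)silane (ArC≡C–OSi(i-Pr)3), via lithium acetylide 12 (not isolated), via lithium ynolate 13 (not isolated)
Conditions: LiN(SiMe3)2, THF, −78 °C; t-BuOOLi (from t-BuOOH and LiN(SiMe3)2), −78 → 0 °C; then TIPSOTf, −78 → 0 °C
Reagents that add atoms: tert-butyl hydroperoxide, CC(C)(C)OO; triisopropylsilyl trifluoromethanesulfonate, CC(C)[Si](OS(=O)(=O)C(F)(F)F)(C(C)C)C(C)C
Why: Electrophilic oxygenation of a lithium acetylide by lithium tert-butyl peroxide gives the lithium ynolate, and the bulky silyl triflate should trap it on oxygen instead of carbon, which is the established way from terminal alkynes to triisopropylsiloxyalkynes.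

Step 8
Reactants: 15 ethoxyacetylene; 16 acetyl chloride
Product: 18 3-ethoxycyclobut-2-en-1-one, via ketene 17 (not isolated)
Conditions: Et3N, Et2O, 0 °C → rt
Reagents that add atoms: none
Why: Dehydrochlorination of acetyl chloride gives ketene, which adds [2+2] to the ynol ether with its carbonyl carbon on the unsubstituted alkyne carbon, the classical ketene–alkoxyalkyne route to 3-alkoxycyclobutenones.

Step 9
Reactants: 14 (Ar-ethynyloxy)tri(propan-2-yl)silane; 18 3-ethoxycyclobut-2-en-1-one
Product: 24 2-{3-[2-(3,5-dimethoxyphenoxy)-3,5-dimethoxyphenoxy]-2,4,6-trimethoxyphenyl}-5-ethoxybenzene-1,3-diol, via vinylketene 19 (not isolated), via vinylcyclobutenone 20 (not isolated), via dienylketene 21 (not isolated), via cyclohexadienone 22 (not isolated), via silyl phenol 23 (not isolated)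
Conditions: 18 (2.5 equiv), toluene, 80 → 110 °C, sealed tube, argon; then n-Bu4NF, THF, 0 °C → rt
Reagents that add atoms: none
Why: Heat should open 18 by four-electron electrocyclic cleavage of its C1–C4 bond to 3-ethoxyvinylketene 19, whose ketene C=C undergoes [2+2] cycloaddition with the siloxyalkyne so that the electrophilic carbonyl carbon bonds to the nucleophilic aryl-bearing alkyne carbon (D1–D2) and the alpha carbon to the siloxy-bearing carbon (D5–D6), giving vinylcyclobutenone 20. A second four-electron opening of 20 gives dienylketene 21, and ring D closes by a thermal six-electron disrotatory electrocyclisation between the ketene carbon and the terminal methylene (D2–D3) to dienone 22, which tautomerises to phenol 23. The closest known reaction is the Danheiser benzannulation of cyclobutenones with alkyl-substituted siloxy- and alkoxyalkynes to give resorcinol monoethers, and 3-alkoxycyclobutenones are known to equilibrate thermally with their vinylketenes. No stereocentre is formed, and the C–D axis of 23 arises racemic and loses its stereogenic character when fluoride unveils the second ortho hydroxyl. The one selectivity needed is the orientation of the [2+2] step, which the oxygen-polarised ynol ether fixes so that OH and OSi flank D1 and OEt lies para to it, while the unproductive opening of 20 is reversible and only the isomer with the ketene cis to the ethoxyvinyl group can close. A silyl ynol ether is used in place of an ethyl one because it cannot shed ethylene by retro-ene fragmentation at the temperature the vinylogous-ester cyclobutenone needs, and the fluoride treatment should also cleave any aryl ester formed when product phenol traps a ketene.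

Step 10
Reactants: 24 2-{3-[2-(3,5-dimethoxyphenoxy)-3,5-dimethoxyphenoxy]-2,4,6-trimethoxyphenyl}-5-ethoxybenzene-1,3-diol
Product: 25 2-{3-[2-(3,5-dihydroxyphenoxy)-3,5-dihydroxyphenoxy]-2,4,6-trihydroxyphenyl}benzene-1,3,5-triol (CNP0210555.0)
Conditions: BBr3 (excess), CH2Cl2, −78 °C → rt; H2O quench under argon; reversed-phase chromatography
Reagents that add atoms: none
Why: Lewis acid ether cleavage, in which BBr3 complexes each alkyl aryl ether oxygen and bromide removes the methyl or ethyl group by SN2 attack, while the diaryl ether and biaryl bonds, which offer no sp3 carbon, should survive.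

Compound list
1 | 5-iodovanillin (4-hydroxy-3-iodo-5-methoxybenzaldehyde) | COc1cc(C=O)cc(I)c1O | starting material
2 | 3,5-dimethoxyphenylboronic acid | COc1cc(OC)cc(B(O)O)c1 | starting material
3 | 4-(3,5-dimethoxyphenoxy)-3-iodo-5-methoxybenzaldehyde | COc1cc(C=O)cc(I)c1Oc1cc(OC)cc(OC)c1 | intermediate
4 | 4-(3,5-dimethoxyphenoxy)-3-iodo-5-methoxyphenyl formate | COc1cc(OC=O)cc(I)c1Oc1cc(OC)cc(OC)c1 | intermediate (not isolated)
5 | 4-(3,5-dimethoxyphenoxy)-3-iodo-5-methoxyphenol | COc1cc(O)cc(I)c1Oc1cc(OC)cc(OC)c1 | intermediate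
6 | 2-(3,5-dimethoxyphenoxy)-1-iodo-3,5-dimethoxybenzene | COc1cc(I)c(Oc2cc(OC)cc(OC)c2)c(OC)c1 | intermediate
7 | 2,4,6-trimethoxyphenol | COc1cc(OC)c(O)c(OC)c1 | starting material
8 | N-[(3-hydroxy-2,4,6-trimethoxyphenyl)methylidene]-N-methylmethanaminium chloride | COc1cc(OC)c(C=[N+](C)C)c(OC)c1O.[Cl-] | intermediate (not isolated)
9 | 3-hydroxy-2,4,6-trimethoxybenzaldehyde | COc1cc(OC)c(C=O)c(OC)c1O | intermediate
10 | 3-[2-(3,5-dimethoxyphenoxy)-3,5-dimethoxyphenoxy]-2,4,6-trimethoxybenzaldehyde | COc1cc(OC)c(C=O)c(OC)c1Oc1cc(OC)cc(OC)c1Oc1cc(OC)cc(OC)c1 | intermediate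
11 | 1-[2-(3,5-dimethoxyphenoxy)-3,5-dimethoxyphenoxy]-3-ethynyl-2,4,6-trimethoxybenzene | C#Cc1c(OC)cc(OC)c(Oc2cc(OC)cc(OC)c2Oc2cc(OC)cc(OC)c2)c1OC | intermediate
12 | lithium acetylide of 11 (ArC≡CLi) | [Li]C#Cc1c(OC)cc(OC)c(Oc2cc(OC)cc(OC)c2Oc2cc(OC)cc(OC)c2)c1OC | intermediate (not isolated)
13 | lithium 2-Ar-ethynolate (ArC≡C–OLi) | [Li]OC#Cc1c(OC)cc(OC)c(Oc2cc(OC)cc(OC)c2Oc2cc(OC)cc(OC)c2)c1OC | intermediate (not isolated)
14 | (Ar-ethynyloxy)tri(propan-2-yl)silane | CC(C)[Si](OC#Cc1c(OC)cc(OC)c(Oc2cc(OC)cc(OC)c2Oc2cc(OC)cc(OC)c2)c1OC)(C(C)C)C(C)C | intermediate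
15 | ethoxyacetylene (ethoxyethyne) | CCOC#C | starting material
16 | acetyl chloride | CC(Cl)=O | starting material
17 | ketene | C=C=O | intermediate (not isolated)
18 | 3-ethoxycyclobut-2-en-1-one | CCOC1=CC(=O)C1 | intermediate
19 | 3-ethoxybuta-1,3-dien-1-one (3-ethoxyvinylketene) | CCOC(=C)C=C=O | intermediate (not isolated)
20 | 2-Ar-4-(1-ethoxyethenyl)-3-(triisopropylsilyloxy)cyclobut-2-en-1-one, racemic at C4 | CCOC(=C)C1C(=O)C(c2c(OC)cc(OC)c(Oc3cc(OC)cc(OC)c3Oc3cc(OC)cc(OC)c3)c2OC)=C1O[Si](C(C)C)(C(C)C)C(C)C | intermediate (not isolated)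
21 | 2-Ar-5-ethoxy-3-(triisopropylsilyloxy)hexa-1,3,5-trien-1-one, ketene carbon and ethoxyvinyl group cis across the central double bond | CCOC(=C)/C=C(O[Si](C(C)C)(C(C)C)C(C)C)\C(=C=O)c1c(OC)cc(OC)c(Oc2cc(OC)cc(OC)c2Oc2cc(OC)cc(OC)c2)c1OC | intermediate (not isolated)
22 | 2-Ar-5-ethoxy-3-(triisopropylsilyloxy)cyclohexa-2,4-dien-1-one | CCOC1=CC(O[Si](C(C)C)(C(C)C)C(C)C)=C(c2c(OC)cc(OC)c(Oc3cc(OC)cc(OC)c3Oc3cc(OC)cc(OC)c3)c2OC)C(=O)C1 | intermediate (not isolated)
23 | 2-Ar-5-ethoxy-3-(triisopropylsilyloxy)phenol, racemic about the C–D axis | CCOc1cc(O)c(-c2c(OC)cc(OC)c(Oc3cc(OC)cc(OC)c3Oc3cc(OC)cc(OC)c3)c2OC)c(O[Si](C(C)C)(C(C)C)C(C)C)c1 | intermediate (not isolated)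
24 | 2-{3-[2-(3,5-dimethoxyphenoxy)-3,5-dimethoxyphenoxy]-2,4,6-trimethoxyphenyl}-5-ethoxybenzene-1,3-diol | CCOc1cc(O)c(-c2c(OC)cc(OC)c(Oc3cc(OC)cc(OC)c3Oc3cc(OC)cc(OC)c3)c2OC)c(O)c1 | intermediate
25 | 2-{3-[2-(3,5-dihydroxyphenoxy)-3,5-dihydroxyphenoxy]-2,4,6-trihydroxyphenyl}benzene-1,3,5-triol | Oc1cc(O)cc(Oc2c(O)cc(O)cc2Oc2c(O)cc(O)c(-c3c(O)cc(O)cc3O)c2O)c1 | target

Total step count: 10.
Longest linear sequence: 8 steps (steps 1, 2, 3, 5, 6, 7, 9 and 10, from 5-iodovanillin).

Steps most likely to fail

Step 9. Opening of the alkoxy-stabilised cyclobutenone may lag behind dimerisation of the vinylketene or thermal silyl migration in the ynol ether. The cycloaddition at an alkyne carbon shielded by two ortho methoxy groups may also be slow. The fallback makes the C5–D1 bond first on simple arenes and sets out from AB iodide 6.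
- Ullmann homocoupling of commercial 2-iodo-1,3,5-trimethoxybenzene (Cu powder, DMF, 150 °C) should give 2,2',4,4',6,6'-hexamethoxybiphenyl F1.
- Mono-formylation (POCl3, DMF, limiting reagent; then water) should pass through iminium salt F2 to 2,2',4,4',6,6'-hexamethoxybiphenyl-3-carbaldehyde F3; all four free positions are equivalent.
- Baeyer–Villiger oxidation (mCPBA, CH2Cl2) to aryl formate F4 and methanolysis (K2CO3, MeOH) should give 2,2',4,4',6,6'-hexamethoxybiphenyl-3-ol F5.
- Ullmann etherification of F5 with 6 under the conditions of step 5 should give 3-[2-(3,5-dimethoxyphenoxy)-3,5-dimethoxyphenoxy]-2,2',4,4',6,6'-hexamethoxybiphenyl F6.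
- BBr3 as in step 10 brings the sequence back to the route at target 25.

Step 5. The C–O bond forms at a centre that ends with three ortho substituents, so reduction of the iodide of 6 or slow turnover of the copper phenoxide may outrun coupling. The fallback reverses the roles of the two rings and again sets out from 6.
- Copper-catalysed hydroxylation of 6 (CuI, 1,10-phenanthroline, KOH, DMSO/H2O, 100 °C) should give 2-(3,5-dimethoxyphenoxy)-3,5-dimethoxyphenol F7.
- Iodination of commercial 2,4,6-trimethoxybenzaldehyde (N-iodosuccinimide, CF3CO2H cat., MeCN) should give 3-iodo-2,4,6-trimethoxybenzaldehyde F8.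
- Coupling of the less hindered phenoxide of F7 with F8 (CuI, N,N-dimethylglycine, Cs2CO3, dioxane, 100 °C) returns to the route at aldehyde 10.

Step 7. Oxygen transfer from the peroxide to the acetylide may be incomplete, or the electron-rich ynolate may be oxidised further before it is silylated. The fallback generates the same ynolate without an oxidant and sets out from aldehyde 10.
- Pinnick oxidation (NaClO2, NaH2PO4, 2-methylbut-2-ene, t-BuOH/H2O) should give 3-[2-(3,5-dimethoxyphenoxy)-3,5-dimethoxyphenoxy]-2,4,6-trimethoxybenzoic acid F9.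
- Methylation (MeI, K2CO3, DMF) should give methyl 3-[2-(3,5-dimethoxyphenoxy)-3,5-dimethoxyphenoxy]-2,4,6-trimethoxybenzoate F10.
- Kowalski ester homologation (CH2Br2, lithium 2,2,6,6-tetramethylpiperidide, THF, −78 °C; then n-BuLi, −78 → 0 °C) should pass through lithium 1-Ar-2,2-dibromoethenolate F11 and, after bromine–lithium exchange and aryl migration, return to the route at lithium ynolate 13. Silylation with TIPSOTf then gives 14 as in step 7.

Further compounds
F1 | step 9 | 2,2',4,4',6,6'-hexamethoxybiphenyl | COc1cc(OC)c(-c2c(OC)cc(OC)cc2OC)c(OC)c1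
F2 | step 9 | N-[(2,2',4,4',6,6'-hexamethoxybiphenyl-3-yl)methylidene]-N-methylmethanaminium chloride | COc1cc(OC)c(-c2c(OC)cc(OC)c(C=[N+](C)C)c2OC)c(OC)c1.[Cl-]
F3 | step 9 | 2,2',4,4',6,6'-hexamethoxybiphenyl-3-carbaldehyde | COc1cc(OC)c(-c2c(OC)cc(OC)c(C=O)c2OC)c(OC)c1
F4 | step 9 | 2,2',4,4',6,6'-hexamethoxybiphenyl-3-yl formate | COc1cc(OC)c(-c2c(OC)cc(OC)c(OC=O)c2OC)c(OC)c1
F5 | step 9 | 2,2',4,4',6,6'-hexamethoxybiphenyl-3-ol | COc1cc(OC)c(-c2c(OC)cc(OC)c(O)c2OC)c(OC)c1
F6 | step 9 | 3-[2-(3,5-dimethoxyphenoxy)-3,5-dimethoxyphenoxy]-2,2',4,4',6,6'-hexamethoxybiphenyl | COc1cc(OC)c(-c2c(OC)cc(OC)c(Oc3cc(OC)cc(OC)c3Oc3cc(OC)cc(OC)c3)c2OC)c(OC)c1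
F7 | step 5 | 2-(3,5-dimethoxyphenoxy)-3,5-dimethoxyphenol | COc1cc(O)c(Oc2cc(OC)cc(OC)c2)c(OC)c1
F8 | step 5 | 3-iodo-2,4,6-trimethoxybenzaldehyde | COc1cc(OC)c(C=O)c(OC)c1I
F9 | step 7 | 3-[2-(3,5-dimethoxyphenoxy)-3,5-dimethoxyphenoxy]-2,4,6-trimethoxybenzoic acid | COc1cc(OC)c(C(=O)O)c(OC)c1Oc1cc(OC)cc(OC)c1Oc1cc(OC)cc(OC)c1
F10 | step 7 | methyl 3-[2-(3,5-dimethoxyphenoxy)-3,5-dimethoxyphenoxy]-2,4,6-trimethoxybenzoate | COC(=O)c1c(OC)cc(OC)c(Oc2cc(OC)cc(OC)c2Oc2cc(OC)cc(OC)c2)c1OC
F11 | step 7 | lithium 1-Ar-2,2-dibromoethenolate | [Li]OC(=C(Br)Br)c1c(OC)cc(OC)c(Oc2cc(OC)cc(OC)c2Oc2cc(OC)cc(OC)c2)c1OC
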